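**Retrosynthetic overview**

1. Target 23 ← octabenzyl dimer 22 (hydrogenolysis) ← Friedel–Crafts disconnection of the interflavan bond C4(upper)–C8(lower) into flavan-3,4-diol 20 and the C8–H nucleophile 15.
2. 15 ← the aryl ether bond O1–C8a of ring C of the lower unit, closed by an aryne cine-cyclization of the acyclic bromo alcohol 12.
3. Enabling feature: ring A of the lower unit is a 2-methylresorcinol nucleus, symmetric about the C6···C8a axis. Its 4,6-dibromide has the bromines on C4a and C8 and its only C–H on C8a: one bromine builds C4a–C4, the other (on C8, next to the C7 oxygen) triggers a C8≡C8a aryne that O1 attacks at C8a, and C8 comes back as the C–H needed for the interflavan bond.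
4. 12 ← dibromide 3 + methyl (S)-glycidate 4 (sets C3), then ring B Grignard on a Weinreb amide and chelation-controlled reduction (sets C2, anti).
5. 20 ← (2R,3R)-taxifolin 16 by benzylation, removal of the C5 oxygen and carbonyl reduction. Ring order: ring C of the lower unit (step 8) on a bought ring A; the rings of the upper unit are bought intact; union in step 13.

Key step: step 8

Assumption: commercial (+)-taxifolin is the (2R,3R) enantiomer, and the 4S centre of the target corresponds to the 3,4-trans (4α→8) interflavan linkage.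

**Route**

Step 1
Reactants: 1 2-methylbenzene-1,3-diol
Product: 2 4,6-dibromo-2-methylbenzene-1,3-diol
Conditions: NBS (2.05 equiv), MeCN, 0 °C to rt
Reagents that add atoms: N-bromosuccinimide, O=C1CCC(=O)N1Br
Why: Electrophilic aromatic bromination should go only to C4 and C6, the two positions ortho/para to both hydroxyl groups, and leave the doubly meta C5–H (the future C8a) untouched.

Step 2
Reactants: 2 4,6-dibromo-2-methylbenzene-1,3-diol
Product: 3 1,5-dibromo-2,4-bis(benzyloxy)-3-methylbenzene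
Conditions: BnBr (2.3 equiv), K2CO3, DMF, 60 °C
Reagents that add atoms: benzyl bromide, BrCc1ccccc1
Why: Williamson ether synthesis of both phenols with a mild carbonate base; the benzyl ethers are the only protecting groups of ring A and fall in the final hydrogenolysis.

Step 3
Reactants: 3 1,5-dibromo-2,4-bis(benzyloxy)-3-methylbenzene; 4 methyl (2S)-oxirane-2-carboxylate
Product: 6 methyl (2S)-3-[2,4-bis(benzyloxy)-5-bromo-3-methylphenyl]-2-hydroxypropanoate, via arylmagnesium chloride 5 (not isolated)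
Conditions: iPrMgCl·LiCl (1.1 equiv), THF, 0 °C to rt; then CuI (10 mol%), 4, −30 °C to 0 °C; aq. NH4Cl
Reagents that add atoms: none
Why: Bromine–magnesium exchange should stop after one of the two equivalent bromides because the arylmagnesium formed is electron-rich, and the copper-catalysed SN2 opening of the glycidic ester at its CH2 terminus joins C4a to C4 without touching the stereocentre, which becomes C3 (S).

Step 4
Reactants: 6 methyl (2S)-3-[2,4-bis(benzyloxy)-5-bromo-3-methylphenyl]-2-hydroxypropanoate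
Product: 7 methyl (2S)-2-(benzyloxy)-3-[2,4-bis(benzyloxy)-5-bromo-3-methylphenyl]propanoate
Conditions: benzyl 2,2,2-trichloroacetimidate (1.5 equiv), TfOH (5 mol%), CH2Cl2/cyclohexane, 0 °C to rt
Reagents that add atoms: benzyl 2,2,2-trichloroacetimidate, N=C(OCc1ccccc1)C(Cl)(Cl)Cl
Why: Acid-catalysed O-benzylation with the trichloroacetimidate uses no base and so keeps the α-stereocentre; this ether later keeps the C3 oxygen out of a five-membered closure in step 8.

Step 5
Reactants: 7 methyl (2S)-2-(benzyloxy)-3-[2,4-bis(benzyloxy)-5-bromo-3-methylphenyl]propanoate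
Product: 8 (2S)-2-(benzyloxy)-3-[2,4-bis(benzyloxy)-5-bromo-3-methylphenyl]-N-methoxy-N-methylpropanamide
Conditions: MeNH(OMe)·HCl (3 equiv), AlMe3 (3 equiv), CH2Cl2, 0 °C to rt; 1 M HCl work-up
Reagents that add atoms: N,O-dimethylhydroxylamine hydrochloride, CNOC.Cl
Why: Weinreb amide formation by aminolysis of the ester with the aluminium amide, which should neither enolise the α-alkoxy ester nor touch the aryl bromide.

Step 6
Reactants: 8 (2S)-2-(benzyloxy)-3-[2,4-bis(benzyloxy)-5-bromo-3-methylphenyl]-N-methoxy-N-methylpropanamide; 9 4-bromo-1,2-bis(benzyloxy)benzene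
Product: 11 (2S)-2-(benzyloxy)-3-[2,4-bis(benzyloxy)-5-bromo-3-methylphenyl]-1-[3,4-bis(benzyloxy)phenyl]propan-1-one, via arylmagnesium bromide 10 (not isolated)
Conditions: 9, Mg turnings, I2 (cat.), THF, reflux; then 8, THF, 0 °C; aq. NH4Cl
Reagents that add atoms: none
Why: Weinreb ketone synthesis, in which the chelated tetrahedral intermediate stops at mono-addition; a Grignard reagent is used instead of an aryllithium so that the ring A bromide is not exchanged.

Step 7
Reactants: 11 (2S)-2-(benzyloxy)-3-[2,4-bis(benzyloxy)-5-bromo-3-methylphenyl]-1-[3,4-bis(benzyloxy)phenyl]propan-1-one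
Product: 12 (1R,2S)-2-(benzyloxy)-3-[2,4-bis(benzyloxy)-5-bromo-3-methylphenyl]-1-[3,4-bis(benzyloxy)phenyl]propan-1-ol
Conditions: Zn(BH4)2, Et2O, −30 °C to 0 °C; aq. NH4Cl
Reagents that add atoms: none
Why: Chelation-controlled reduction: zinc bridges the carbonyl and the α-benzyloxy oxygen and hydride enters from the face of the α-hydrogen, which should give the 1,2-anti alcohol (1R), the relative configuration that becomes 2,3-trans after a ring closure that retains C2.

Step 8
Reactants: 12 (1R,2S)-2-(benzyloxy)-3-[2,4-bis(benzyloxy)-5-bromo-3-methylphenyl]-1-[3,4-bis(benzyloxy)phenyl]propan-1-ol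
Product: 15 (2R,3S)-3,5,7-tris(benzyloxy)-2-[3,4-bis(benzyloxy)phenyl]-6-methyl-3,4-dihydro-2H-chromene (penta-O-benzyl-6-methylcatechin), via aryne lithium alkoxide 13 (not isolated), via 8-lithiochromane 14 (not isolated)
Conditions: lithium 2,2,6,6-tetramethylpiperidide (3.0 equiv, from 2,2,6,6-tetramethylpiperidine and n-BuLi), THF, −78 °C to 0 °C; aq. NH4Cl
Reagents that add atoms: none
Why: The lithium amide should first form the C2 alkoxide and then remove the only ring A proton, C8a–H (ortho to the C8 bromine), so that loss of LiBr gives the C8≡C8a aryne 13, to which the tethered alkoxide O1 adds in the ring plane to give aryllithium 14, protonated on work-up. The closest known reaction type is the aryne ring closure by a tethered oxygen nucleophile (cine-substitution of a meta-halide), long used for benzo-fused oxygen and nitrogen heterocycles. The pyran ring C of the lower unit closes in a 6-exo mode by the O1–C8a bond alone. No stereocentre is formed: C2 and C3 keep the anti relationship set in steps 3 and 7, because the new bond is made at the aryl carbon and neither C–O bond of the side chain is touched, so the product is the 2,3-trans flavan. The step needs regiocontrol of aryne formation and of the addition: the bromine has a single ortho hydrogen, and both the tether at C4a and the inductive pull of the C7 benzyloxy group (which polarises the aryne so that the carbanion develops at C8, next to oxygen) send O1 to C8a. Chemoselectivity over a five-membered closure is secured because the C3 oxygen is a benzyl ether and only O1 is anionic.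

Step 9
Reactants: 16 (2R,3R)-2-(3,4-dihydroxyphenyl)-3,5,7-trihydroxy-2,3-dihydro-4H-chromen-4-one (taxifolin)
Product: 17 (2R,3R)-7-(benzyloxy)-2-[3,4-bis(benzyloxy)phenyl]-3,5-dihydroxy-2,3-dihydro-4H-chromen-4-one
Conditions: BnBr (3.3 equiv), K2CO3, DMF, 0 °C to rt
Reagents that add atoms: benzyl bromide, BrCc1ccccc1
Why: Williamson ether synthesis under mild carbonate conditions should alkylate the three acidic phenols while the 5-OH, hydrogen-bonded to the C4 carbonyl, and the secondary 3-OH stay free; C2 and C3 come unchanged from the chiral pool.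

Step 10
Reactants: 17 (2R,3R)-7-(benzyloxy)-2-[3,4-bis(benzyloxy)phenyl]-3,5-dihydroxy-2,3-dihydro-4H-chromen-4-one
Product: 18 (2R,3R)-7-(benzyloxy)-2-[3,4-bis(benzyloxy)phenyl]-3-hydroxy-4-oxo-3,4-dihydro-2H-chromen-5-yl trifluoromethanesulfonate
Conditions: PhNTf2 (1.2 equiv), K2CO3, DMF, rt
Reagents that add atoms: N-phenylbis(trifluoromethanesulfonimide), O=S(=O)(N(c1ccccc1)S(=O)(=O)C(F)(F)F)C(F)(F)F
Why: Phenol-selective sulfonylation: the triflimide reagent transfers the triflyl group to the phenoxide but not to the secondary alcohol.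

Step 11
Reactants: 18 (2R,3R)-7-(benzyloxy)-2-[3,4-bis(benzyloxy)phenyl]-3-hydroxy-4-oxo-3,4-dihydro-2H-chromen-5-yl trifluoromethanesulfonate
Product: 19 (2R,3R)-7-(benzyloxy)-2-[3,4-bis(benzyloxy)phenyl]-3-hydroxy-2,3-dihydro-4H-chromen-4-one
Conditions: Pd(OAc)2 (5 mol%), PPh3 (10 mol%), HCO2H, Et3N, DMF, 60 °C
Reagents that add atoms: none
Why: Palladium-catalysed reductive cleavage of the aryl triflate with formate as hydride source (oxidative addition to zerovalent palladium is helped by the ortho carbonyl) deletes the C5 oxygen without touching the benzyl ethers or C2/C3.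

Step 12
Reactants: 19 (2R,3R)-7-(benzyloxy)-2-[3,4-bis(benzyloxy)phenyl]-3-hydroxy-2,3-dihydro-4H-chromen-4-one
Product: 20 (2R,3S,4R)-7-(benzyloxy)-2-[3,4-bis(benzyloxy)phenyl]-3,4-dihydro-2H-chromene-3,4-diol
Conditions: NaBH4, THF/MeOH, 0 °C
Reagents that add atoms: none
Why: Borohydride reduction of the ketone by axial hydride delivery should give mainly the equatorial 4-OH (3,4-trans, 4R); the C4 configuration is not critical because C4 is ionised in step 13.

Step 13
Reactants: 20 (2R,3S,4R)-7-(benzyloxy)-2-[3,4-bis(benzyloxy)phenyl]-3,4-dihydro-2H-chromene-3,4-diol; 15 (2R,3S)-3,5,7-tris(benzyloxy)-2-[3,4-bis(benzyloxy)phenyl]-6-methyl-3,4-dihydro-2H-chromene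
Product: 22 (2R,3S,4S)-7-(benzyloxy)-2-[3,4-bis(benzyloxy)phenyl]-4-[(2R,3S)-3,5,7-tris(benzyloxy)-2-[3,4-bis(benzyloxy)phenyl]-6-methyl-3,4-dihydro-2H-chromen-8-yl]-3,4-dihydro-2H-chromen-3-ol, via flavan-4-yl cation 21 (not isolated)
Conditions: 15 (2.5 equiv, excess recovered), BF3·OEt2 (0.3 equiv), 4 Å molecular sieves, CH2Cl2, −40 °C to 0 °C
Reagents that add atoms: none
Why: Lewis-acid ionisation of the benzylic 4-OH gives cation 21 (stabilised by the para C7 oxygen), and Friedel–Crafts attack by C8 of 15, its only free and most electron-rich position (C6 is blocked by the methyl group), should occur anti to the 3-hydroxyl on the half-chair cation and so set C4 as S (3,4-trans, 2,4-cis).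

Step 14
Reactants: 22 octabenzyl dimer
Product: 23 (2R,3S,4S)-2-(3,4-dihydroxyphenyl)-4-[(2R,3S)-2-(3,4-dihydroxyphenyl)-3,5,7-trihydroxy-6-methyl-3,4-dihydro-2H-chromen-8-yl]-3,4-dihydro-2H-chromene-3,7-diol (target)
Conditions: H2 (1 atm), Pd(OH)2/C, THF/MeOH/H2O, rt
Reagents that add atoms: none
Why: Hydrogenolysis of the eight benzyl ethers under neutral conditions should leave the stereocentres, the cyclic benzylic ethers and the interflavan bond intact.

**Compound list**

1 | 2-methylbenzene-1,3-diol (2-methylresorcinol) | Cc1c(O)cccc1O | starting material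
2 | 4,6-dibromo-2-methylbenzene-1,3-diol | Cc1c(O)c(Br)cc(Br)c1O | intermediate
3 | 1,5-dibromo-2,4-bis(benzyloxy)-3-methylbenzene | Cc1c(OCc2ccccc2)c(Br)cc(Br)c1OCc1ccccc1 | intermediate
4 | methyl (2S)-oxirane-2-carboxylate (methyl (S)-glycidate) | COC(=O)[C@@H]1CO1 | starting material
5 | [2,4-bis(benzyloxy)-5-bromo-3-methylphenyl]magnesium chloride | Cc1c(OCc2ccccc2)c(Br)cc([Mg]Cl)c1OCc1ccccc1 | intermediate (not isolated)
6 | methyl (2S)-3-[2,4-bis(benzyloxy)-5-bromo-3-methylphenyl]-2-hydroxypropanoate | COC(=O)[C@@H](O)Cc1cc(Br)c(OCc2ccccc2)c(C)c1OCc1ccccc1 | intermediate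
7 | methyl (2S)-2-(benzyloxy)-3-[2,4-bis(benzyloxy)-5-bromo-3-methylphenyl]propanoate | COC(=O)[C@@H](OCc1ccccc1)Cc1cc(Br)c(OCc2ccccc2)c(C)c1OCc1ccccc1 | intermediate
8 | (2S)-2-(benzyloxy)-3-[2,4-bis(benzyloxy)-5-bromo-3-methylphenyl]-N-methoxy-N-methylpropanamide | CON(C)C(=O)[C@@H](OCc1ccccc1)Cc1cc(Br)c(OCc2ccccc2)c(C)c1OCc1ccccc1 | intermediate
9 | 4-bromo-1,2-bis(benzyloxy)benzene | Brc1ccc(OCc2ccccc2)c(OCc2ccccc2)c1 | starting material
10 | [3,4-bis(benzyloxy)phenyl]magnesium bromide | Br[Mg]c1ccc(OCc2ccccc2)c(OCc2ccccc2)c1 | intermediate (not isolated)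
11 | (2S)-2-(benzyloxy)-3-[2,4-bis(benzyloxy)-5-bromo-3-methylphenyl]-1-[3,4-bis(benzyloxy)phenyl]propan-1-one | O=C(c1ccc(OCc2ccccc2)c(OCc2ccccc2)c1)[C@@H](OCc1ccccc1)Cc1cc(Br)c(OCc2ccccc2)c(C)c1OCc1ccccc1 | intermediate
12 | (1R,2S)-2-(benzyloxy)-3-[2,4-bis(benzyloxy)-5-bromo-3-methylphenyl]-1-[3,4-bis(benzyloxy)phenyl]propan-1-ol | O[C@H](c1ccc(OCc2ccccc2)c(OCc2ccccc2)c1)[C@@H](OCc1ccccc1)Cc1cc(Br)c(OCc2ccccc2)c(C)c1OCc1ccccc1 | intermediate
13 | lithium (1R,2S)-2-(benzyloxy)-1-[3,4-bis(benzyloxy)phenyl]-3-[2,4-bis(benzyloxy)-3-methyl-5,6-didehydrophenyl]propan-1-olate (C8≡C8a aryne) | [Li]O[C@H](c1ccc(OCc2ccccc2)c(OCc2ccccc2)c1)[C@@H](OCc1ccccc1)CC1=C(OCc2ccccc2)C(C)=C(OCc2ccccc2)C#C1 | intermediate (not isolated)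
14 | [(2R,3S)-3,5,7-tris(benzyloxy)-2-[3,4-bis(benzyloxy)phenyl]-6-methyl-3,4-dihydro-2H-chromen-8-yl]lithium | [Li]c1c(OCc2ccccc2)c(C)c(OCc2ccccc2)c2c1O[C@H](c1ccc(OCc3ccccc3)c(OCc3ccccc3)c1)[C@@H](OCc1ccccc1)C2 | intermediate (not isolated)
15 | (2R,3S)-3,5,7-tris(benzyloxy)-2-[3,4-bis(benzyloxy)phenyl]-6-methyl-3,4-dihydro-2H-chromene | Cc1c(OCc3ccccc3)c2c(cc1OCc1ccccc1)O[C@H](c1ccc(OCc3ccccc3)c(OCc3ccccc3)c1)[C@@H](OCc1ccccc1)C2 | intermediate
16 | (2R,3R)-2-(3,4-dihydroxyphenyl)-3,5,7-trihydroxy-2,3-dihydro-4H-chromen-4-one (taxifolin) | O=C1c2c(O)cc(O)cc2O[C@H](c2ccc(O)c(O)c2)[C@H]1O | starting material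
17 | (2R,3R)-7-(benzyloxy)-2-[3,4-bis(benzyloxy)phenyl]-3,5-dihydroxy-2,3-dihydro-4H-chromen-4-one | O=C1c2c(O)cc(OCc3ccccc3)cc2O[C@H](c2ccc(OCc3ccccc3)c(OCc3ccccc3)c2)[C@H]1O | intermediate
18 | (2R,3R)-7-(benzyloxy)-2-[3,4-bis(benzyloxy)phenyl]-3-hydroxy-4-oxo-3,4-dihydro-2H-chromen-5-yl trifluoromethanesulfonate | O=C1c2c(OS(=O)(=O)C(F)(F)F)cc(OCc3ccccc3)cc2O[C@H](c2ccc(OCc3ccccc3)c(OCc3ccccc3)c2)[C@H]1O | intermediate
19 | (2R,3R)-7-(benzyloxy)-2-[3,4-bis(benzyloxy)phenyl]-3-hydroxy-2,3-dihydro-4H-chromen-4-one | O=C1c2ccc(OCc3ccccc3)cc2O[C@H](c2ccc(OCc3ccccc3)c(OCc3ccccc3)c2)[C@H]1O | intermediate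
20 | (2R,3S,4R)-7-(benzyloxy)-2-[3,4-bis(benzyloxy)phenyl]-3,4-dihydro-2H-chromene-3,4-diol | O[C@@H]1c2ccc(OCc3ccccc3)cc2O[C@H](c2ccc(OCc3ccccc3)c(OCc3ccccc3)c2)[C@H]1O | intermediate
21 | (2R,3S)-7-(benzyloxy)-2-[3,4-bis(benzyloxy)phenyl]-3-hydroxy-3,4-dihydro-2H-chromen-4-ylium | [CH+]1c2ccc(OCc3ccccc3)cc2O[C@H](c2ccc(OCc3ccccc3)c(OCc3ccccc3)c2)[C@H]1O | intermediate (not isolated)
22 | (2R,3S,4S)-7-(benzyloxy)-2-[3,4-bis(benzyloxy)phenyl]-4-[(2R,3S)-3,5,7-tris(benzyloxy)-2-[3,4-bis(benzyloxy)phenyl]-6-methyl-3,4-dihydro-2H-chromen-8-yl]-3,4-dihydro-2H-chromen-3-ol | Cc1c(OCc5ccccc5)c2c(c([C@@H]3c4ccc(OCc5ccccc5)cc4O[C@H](c4ccc(OCc5ccccc5)c(OCc5ccccc5)c4)[C@H]3O)c1OCc1ccccc1)O[C@H](c1ccc(OCc3ccccc3)c(OCc3ccccc3)c1)[C@@H](OCc1ccccc1)C2 | intermediate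
23 | (2R,3S,4S)-2-(3,4-dihydroxyphenyl)-4-[(2R,3S)-2-(3,4-dihydroxyphenyl)-3,5,7-trihydroxy-6-methyl-3,4-dihydro-2H-chromen-8-yl]-3,4-dihydro-2H-chromene-3,7-diol | Cc1c(O)c2c(c([C@@H]3c4ccc(O)cc4O[C@H](c4ccc(O)c(O)c4)[C@H]3O)c1O)O[C@H](c1ccc(O)c(O)c1)[C@@H](O)C2 | target

**Step count and risks**

Total step count: 14. Longest linear sequence: 10 steps (steps 1 to 8, then 13 and 14); the upper unit is a four-step branch (steps 9 to 12).

Steps most likely to fail:

1. Step 8 (aryne ring closure). The aryne may be captured by the amide base or by the neighbouring C3 benzyloxy oxygen instead of the lithium alkoxide, or benzylic ether positions may be metalated before bromide is lost. The fallback sets out from 12 and comes back at 15. Metalation of C8a–H at −78 °C with lithium 2,2,6,6-tetramethylpiperidide in the presence of ZnCl2·2LiCl would trap the aryl anion as an arylzinc that cannot eliminate, and iodine would then give (1R,2S)-2-(benzyloxy)-3-[2,4-bis(benzyloxy)-5-bromo-6-iodo-3-methylphenyl]-1-[3,4-bis(benzyloxy)phenyl]propan-1-ol F1. An Ullmann etherification at the C–I bond (CuI, 1,10-phenanthroline, Cs2CO3, toluene, 100 °C) would close ring C to (2R,3S)-8-bromo-3,5,7-tris(benzyloxy)-2-[3,4-bis(benzyloxy)phenyl]-6-methyl-3,4-dihydro-2H-chromene F2. Bromine–lithium exchange (n-BuLi, THF, −78 °C) and protonation with MeOH would give 15.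

2. Step 13 (interflavan Friedel–Crafts union). The cation may alkylate the electron-rich ring A of a second molecule of 20 (oligomer formation), and facial selectivity at C4 may be incomplete. The fallback sets out from 19 and 15 and comes back at 23. Hydrogenolysis of 19 (H2, Pd(OH)2/C) would give (2R,3R)-2-(3,4-dihydroxyphenyl)-3,7-dihydroxy-2,3-dihydro-4H-chromen-4-one F3, and NaBH4 would reduce it to (2R,3S,4R)-2-(3,4-dihydroxyphenyl)-3,4-dihydro-2H-chromene-3,4,7-triol F4. Hydrogenolysis of 15 would give (2R,3S)-2-(3,4-dihydroxyphenyl)-6-methyl-3,4-dihydro-2H-chromene-3,5,7-triol F5. The protecting-group-free condensation of F4 with an excess of F5 in 0.1 M aqueous HCl at rt (the classical acid-catalysed flavan-3,4-diol condensation) would give 23 directly, with the C4 epimers separated on Sephadex LH-20.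

3. Step 10 (triflation of the 5-OH). Sulfonylation of the hydrogen-bonded 5-OH may be slow, so that long exposure to base opens or epimerises the dihydroflavonol ring. The fallback sets out from 17 and comes back at 20, bypassing steps 11 and 12. NaBH4 would first reduce the ketone to (2R,3S,4R)-7-(benzyloxy)-2-[3,4-bis(benzyloxy)phenyl]-3,4-dihydro-2H-chromene-3,4,5-triol F6, whose 5-OH is no longer hydrogen-bonded. Triflation under mild conditions (PhNTf2, Et3N, CH2Cl2, 0 °C) would give (2R,3S,4R)-7-(benzyloxy)-2-[3,4-bis(benzyloxy)phenyl]-3,4-dihydroxy-3,4-dihydro-2H-chromen-5-yl trifluoromethanesulfonate F7. Reduction with Pd(OAc)2/PPh3/HCO2H/Et3N would then give 20.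

**Further compounds**

F1 | step 8 | (1R,2S)-2-(benzyloxy)-3-[2,4-bis(benzyloxy)-5-bromo-6-iodo-3-methylphenyl]-1-[3,4-bis(benzyloxy)phenyl]propan-1-ol | O[C@H](c1ccc(OCc2ccccc2)c(OCc2ccccc2)c1)[C@@H](OCc1ccccc1)Cc1c(I)c(Br)c(OCc2ccccc2)c(C)c1OCc1ccccc1
F2 | step 8 | (2R,3S)-8-bromo-3,5,7-tris(benzyloxy)-2-[3,4-bis(benzyloxy)phenyl]-6-methyl-3,4-dihydro-2H-chromene | Cc1c(OCc3ccccc3)c2c(c(Br)c1OCc1ccccc1)O[C@H](c1ccc(OCc3ccccc3)c(OCc3ccccc3)c1)[C@@H](OCc1ccccc1)C2
F3 | step 13 | (2R,3R)-2-(3,4-dihydroxyphenyl)-3,7-dihydroxy-2,3-dihydro-4H-chromen-4-one | O=C1c2ccc(O)cc2O[C@H](c2ccc(O)c(O)c2)[C@H]1O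
F4 | step 13 | (2R,3S,4R)-2-(3,4-dihydroxyphenyl)-3,4-dihydro-2H-chromene-3,4,7-triol | O[C@@H]1c2ccc(O)cc2O[C@H](c2ccc(O)c(O)c2)[C@H]1O
F5 | step 13 | (2R,3S)-2-(3,4-dihydroxyphenyl)-6-methyl-3,4-dihydro-2H-chromene-3,5,7-triol | Cc1c(O)c2c(cc1O)O[C@H](c1ccc(O)c(O)c1)[C@@H](O)C2
F6 | step 10 | (2R,3S,4R)-7-(benzyloxy)-2-[3,4-bis(benzyloxy)phenyl]-3,4-dihydro-2H-chromene-3,4,5-triol | O[C@@H]1c2c(O)cc(OCc3ccccc3)cc2O[C@H](c2ccc(OCc3ccccc3)c(OCc3ccccc3)c2)[C@H]1O
F7 | step 10 | (2R,3S,4R)-7-(benzyloxy)-2-[3,4-bis(benzyloxy)phenyl]-3,4-dihydroxy-3,4-dihydro-2H-chromen-5-yl trifluoromethanesulfonate | O[C@@H]1c2c(OS(=O)(=O)C(F)(F)F)cc(OCc3ccccc3)cc2O[C@H](c2ccc(OCc3ccccc3)c(OCc3ccccc3)c2)[C@H]1O
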